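The target is the ring-opened form of a β-methylbutenolide. Across the C13=C14 bond the C12 oxygen and the C15 carboxyl lie on the same side, so an O12–C15 lactone can be closed and later reopened. The plan therefore rests on cutting C12–C13, next to that alkene. One nickel/chromium coupling joins a geometrically pure (Z)-β-iodocrotonate to a C12 aldehyde, sets C12 as S under ligand control and lactonises in the same flask. The aldehyde is a trans-decalin (rings A and B) carved from podocarpic acid. Ring C supplies C11, C12 and, through C14, the 8(17)-methylene, while C19 is masked as a silylethyl ester.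

Key step: step 10

Remarks before the steps
- Numbering: podocarpane/labdane numbering is used throughout. C14 of podocarpic acid ends as C17, and C13 is excised.
- Configuration check: the target is 12S,13Z in the normal labdane series (5α-H, 9α-H, 10β-CH3, axial 4β-CO2H). Rings A and B match natural (+)-podocarpic acid. 12S requires attack on the Re face of the C12 aldehyde.
- Assumption: the (R)-tert-leucinol-derived ligand L* is taken to direct Re-face attack. The sense is calibrated in a pilot run with both antipodes, which are equally accessible, and the matching one is used.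
- The dissolving-metal reduction is run on the free C19 acid, because an ester would not survive it.
- No ring-opened Δ8(9) aldehyde is used. Moving a tetrasubstituted ring alkene into an exocyclic enal is thermodynamically doubtful, and two cis CH2C=O arms would condense with each other. C9 is therefore set by hydrogenation, and C13 leaves as methyl formate in the step that creates the 8(17)-methylene.
- The lactone is opened before fluoride is applied, so that basic fluoride never meets the acidic C12–H of the butenolide.

Step 1
Reactants: 1 (+)-podocarpic acid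
Product: 2 O-methylpodocarpic acid (12-methoxypodocarpa-8,11,13-trien-19-oic acid)
Conditions: Me2SO4 (1.2 equiv), NaOH (3 equiv), H2O, 0 °C to rt; then cold dilute HCl
Reagents that add atoms: dimethyl sulfate, COS(=O)(=O)OC
Why: Williamson-type O-methylation works here because in aqueous NaOH the phenoxide O12 is far more nucleophilic than the hydrated, sterically buried axial C19 carboxylate, so the acid stays free as the next step requires.

Step 2
Reactants: 2 O-methylpodocarpic acid
Product: 5 12-oxopodocarp-9(11)-en-19-oic acid (8β-H), via Birch diene 3 (not isolated), via unconjugated enone 4 (not isolated)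
Conditions: Li, NH3(l)/THF/t-BuOH, −78 to −33 °C; NH4Cl; then 3 M HCl, THF, 60 °C
Reagents that add atoms: water, O
Why: Birch reduction of the anisole ring leaves the two alkenes where they are best substituted (C12=C13 bearing OMe and the tetrasubstituted C8=C9) while the lithium carboxylate resists electron transfer, and aqueous acid then hydrolyses the enol ether and conjugates the alkene into C9=C11 with equilibrium protonation of C8 to the more stable 8β-H epimer, a centre that step 6 erases anyway.

Step 3
Reactants: 5 12-oxopodocarp-9(11)-en-19-oic acid; 6 2-(trimethylsilyl)ethanol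
Product: 7 2-(trimethylsilyl)ethyl 12-oxopodocarp-9(11)-en-19-oate
Conditions: PPh3, DIAD, THF, 0 °C to rt
Reagents that add atoms: none
Why: Mitsunobu esterification succeeds where acyl-transfer methods stall, because the hindered C19 carboxylate only has to act as a nucleophile towards the unhindered primary carbon of the alkoxyphosphonium ion derived from 6, and no stereocentre is involved.

Step 4
Reactants: 7 2-(trimethylsilyl)ethyl 12-oxopodocarp-9(11)-en-19-oate
Product: 8 2-(trimethylsilyl)ethyl 12-oxo-8β,9α-podocarpan-19-oate
Conditions: H2 (1–4 atm), 10% Pd/C, EtOAc, rt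
Reagents that add atoms: none
Why: Heterogeneous catalytic hydrogenation adds hydrogen syn to the α face of C9=C11, the β face being screened by the axial C20 methyl on the neighbouring C10, which sets 9α-H with C11 equatorial (the trans-anti-trans array) and leaves ketone and ester untouched.

Step 5
Reactants: 8 2-(trimethylsilyl)ethyl 12-oxo-8β,9α-podocarpan-19-oate
Product: 9 2-(trimethylsilyl)ethyl 12-(trimethylsilyloxy)podocarp-12-en-19-oate
Conditions: LiN(i-Pr)2, THF, −78 °C; Me3SiCl, −78 to 0 °C; pentane, cold aq NaHCO3
Reagents that add atoms: chlorotrimethylsilane, C[Si](C)(C)Cl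
Why: Kinetic enolate formation and O-silylation should go towards C13 because the axial H11 sits in the crowded bay under the C20 methyl and C1, and because a trans-fused six-membered ketone of this type (compare 5α-3-keto steroids) also prefers the enol double bond pointing away from the ring fusion, so kinetic and thermodynamic preferences agree, while the C19 ester has no α-hydrogen.

Step 6
Reactants: 9 2-(trimethylsilyl)ethyl 12-(trimethylsilyloxy)podocarp-12-en-19-oate
Product: 11 13,14,15,16-tetranorlabd-8(17)-ene-12,19-dioic acid 19-[2-(trimethylsilyl)ethyl] ester, via methoxy hydroperoxide 10 (not isolated)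
Conditions: O3, CH2Cl2/MeOH (1:1), −78 °C; N2 purge; then FeSO4·7H2O (1.2 equiv), Cu(OAc)2·H2O (2 equiv), MeOH, −20 °C to rt
Reagents that add atoms: ozone, [O-][O+]=O; methanol, CO (enters intermediate 10 only and leaves again)
Why: Ozonolysis of the silyl enol ether splits into the C12 silyl ester and the C13 carbonyl oxide, which methanol traps as α-methoxy hydroperoxide 10, after which divalent iron cleaves the O–O bond, the alkoxyl radical undergoes β-scission of C13–C14 with loss of methyl formate, and Cu(OAc)2 oxidises the primary C14 radical through an alkylcopper species whose only β-hydrogen is H8, so the 8(17)-methylene is the sole possible alkene (iron/copper fragmentation of α-alkoxy hydroperoxides) and C9 is not touched.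

Step 7
Reactants: 11 13,14,15,16-tetranorlabd-8(17)-ene-12,19-dioic acid 19-[2-(trimethylsilyl)ethyl] ester
Product: 12 C12 N-methoxy-N-methylamide (Weinreb amide) of 11
Conditions: MeNHOMe·HCl, EDC·HCl, DMAP (cat.), i-Pr2NEt, CH2Cl2, 0 °C to rt
Reagents that add atoms: N,O-dimethylhydroxylamine hydrochloride, CNOC.Cl
Why: Carbodiimide amide coupling of the unhindered C12 acid gives the Weinreb amide, chosen because its chelated tetrahedral adduct stops hydride reduction cleanly at the aldehyde stage.

Step 8
Reactants: 12 C12 Weinreb amide
Product: 13 2-(trimethylsilyl)ethyl 12-oxo-13,14,15,16-tetranorlabd-8(17)-en-19-oate (decalin C12 aldehyde)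
Conditions: i-Bu2AlH (1.2 equiv), THF, −78 °C; aq potassium sodium tartrate; used promptly
Reagents that add atoms: none
Why: Hydride addition to the Weinreb amide gives a chelated aluminium hemiaminal that collapses to the aldehyde only on work-up, while the neopentyl-type axial C19 ester is too hindered to react with about one equivalent of i-Bu2AlH at −78 °C and the alkene is inert.

Step 9
Reactants: 14 methyl but-2-ynoate
Product: 15 methyl (Z)-3-iodobut-2-enoate
Conditions: NaI (1.6 equiv), AcOH, 115 °C
Reagents that add atoms: sodium iodide, [Na+].[I-]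
Why: Conjugate hydroiodination of the ynoate proceeds as a net anti addition of HI (iodide to C3, proton to C2 from the opposite side), which places iodine cis to the ester and so fixes the Z geometry needed for lactonisation.

Step 10
Reactants: 13 decalin C12 aldehyde; 15 methyl (Z)-3-iodobut-2-enoate (2 equiv)
Product: 18 (12S)-labda-8(17),13-dien-15,12-olide 19-[2-(trimethylsilyl)ethyl] ester (C12 butenolide), via alkenylchromium 16 (not isolated), via chromium alkoxide 17 (not isolated)
Conditions: CrCl2 (4 equiv), L* = (R)-N-[2-(4-tert-butyl-4,5-dihydrooxazol-2-yl)-6-methylphenyl]methanesulfonamide (4.4 equiv), Et3N (4.4 equiv), THF, rt, 1 h; then NiCl2 (2 mol %), 13 and 15, rt; aq potassium sodium tartrate/NaHCO3; SiO2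
Reagents that add atoms: none
Why: Oxidative addition of the C13–I bond of 15 to zerovalent nickel (generated from NiCl2 by CrCl2) is followed by transmetallation to trivalent chromium, two CrCl2 being consumed per iodide, and the alkenylchromium 16 adds to the aldehyde carbon C12 of 13. Because the ester is cis to the new C12–O bond across C13=C14, the alkoxide oxygen of 17 is held next to C15, and a 5-exo-trig addition–elimination at that carbonyl releases methoxide and forms the five-membered lactone ring. The closest known chemistry is the Nozaki–Hiyama–Kishi coupling of (Z)-β-iodo enoates with aldehydes that ends in butenolides, combined with the ligand-controlled variant run with oxazoline–sulfonamide chromium complexes. C12 is the only new stereocentre and is set by the ligand sphere on chromium, which has to steer C13 to the Re face of the aldehyde to give 12S, since the nearest substrate centre C9 is β to the carbonyl and offers only weak 1,3-induction. The step needs chemoselectivity for the aldehyde, secured by the low basicity and carbonyl selectivity of organochromium reagents, so the acidic C11 methylene, the 8(17)-methylene and the buried C19 ester are left alone. It also needs retention of the Z geometry, secured by the trisubstituted iodide and a low nickel loading, and any E adduct cannot lactonise and is removed by chromatography.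

Step 11
Reactants: 18 C12 butenolide
Product: 20 (12S,13Z)-12-hydroxylabda-8(17),13-diene-15,19-dioic acid (target), via lithium carboxylate 19 (not isolated)
Conditions: LiOH (1.5 equiv), THF/H2O (3:1), 0 °C, short contact; concentrate cold; Bu4NF (4 equiv), THF, rt; then EtOAc/cold 0.1 M HCl to pH 4, 0 °C, immediate extraction, evaporation below rt
Reagents that add atoms: lithium hydroxide, [Li+].[OH-]
Why: Saponification of the butenolide at C15 comes first because the resulting (Z)-γ-hydroxy carboxylate no longer has an acidic C12–H, so the basic fluoride that then triggers β-silyl fragmentation of the otherwise unhydrolysable axial C19 ester (loss of Me3SiF and ethene) cannot epimerise C12, and protonation in a cold two-phase system with immediate extraction keeps acid-catalysed relactonisation slow, no stereocentre or alkene geometry being touched.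

Compound list
1 | (+)-podocarpic acid | Oc1ccc2CC[C@@H]3[C@](C)(CCC[C@]3(C)C(=O)O)c2c1 | starting material
2 | O-methylpodocarpic acid | COc1ccc2CC[C@@H]3[C@](C)(CCC[C@]3(C)C(=O)O)c2c1 | intermediate
3 | 12-methoxypodocarpa-8,12-dien-19-oic acid (Birch diene) | C1C[C@@H]2[C@](C)(CCC[C@]2(C)C(=O)O)C3=C1CC=C(OC)C3 | intermediate
4 | 12-oxopodocarp-8-en-19-oic acid (unconjugated enone) | C1C[C@@H]2[C@](C)(CCC[C@]2(C)C(=O)O)C3=C1CCC(=O)C3 | intermediate
5 | 12-oxopodocarp-9(11)-en-19-oic acid, 8β-H | C1C[C@@H]2[C@](C)(CCC[C@]2(C)C(=O)O)C3=CC(=O)CC[C@@H]31 | intermediate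
6 | 2-(trimethylsilyl)ethanol | OCC[Si](C)(C)C | starting material
7 | 2-(trimethylsilyl)ethyl 12-oxopodocarp-9(11)-en-19-oate | C1C[C@@H]2[C@](C)(CCC[C@]2(C)C(=O)OCC[Si](C)(C)C)C3=CC(=O)CC[C@@H]31 | intermediate
8 | 2-(trimethylsilyl)ethyl 12-oxo-8β,9α-podocarpan-19-oate | C1C[C@@H]2[C@](C)(CCC[C@]2(C)C(=O)OCC[Si](C)(C)C)[C@H]3CC(=O)CC[C@@H]31 | intermediate
9 | 2-(trimethylsilyl)ethyl 12-(trimethylsilyloxy)podocarp-12-en-19-oate | C1C[C@@H]2[C@](C)(CCC[C@]2(C)C(=O)OCC[Si](C)(C)C)[C@H]3CC(O[Si](C)(C)C)=CC[C@@H]31 | intermediate
10 | 12,13-seco methoxy hydroperoxide (C12 trimethylsilyl ester, C13 CH(OMe)OOH, both C13 epimers) | C1C[C@@H]2[C@](C)(CCC[C@]2(C)C(=O)OCC[Si](C)(C)C)[C@@H](CC(=O)O[Si](C)(C)C)[C@@H]1CC(OC)OO | intermediate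
11 | 13,14,15,16-tetranorlabd-8(17)-ene-12,19-dioic acid 19-[2-(trimethylsilyl)ethyl] ester | C=C1CC[C@@H]2[C@](C)(CCC[C@]2(C)C(=O)OCC[Si](C)(C)C)[C@H]1CC(=O)O | intermediate
12 | C12 N-methoxy-N-methylamide of 11 | C=C1CC[C@@H]2[C@](C)(CCC[C@]2(C)C(=O)OCC[Si](C)(C)C)[C@H]1CC(=O)N(C)OC | intermediate
13 | 2-(trimethylsilyl)ethyl 12-oxo-13,14,15,16-tetranorlabd-8(17)-en-19-oate (C12 aldehyde) | C=C1CC[C@@H]2[C@](C)(CCC[C@]2(C)C(=O)OCC[Si](C)(C)C)[C@H]1CC=O | intermediate
14 | methyl but-2-ynoate | CC#CC(=O)OC | starting material
15 | methyl (Z)-3-iodobut-2-enoate | C/C(I)=C/C(=O)OC | intermediate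
16 | (Z)-alkenylchromium dichloride from 15 (chiral ligand omitted) | C/C([Cr](Cl)Cl)=C/C(=O)OC | intermediate
17 | chromium alkoxide of the methyl (12S,13Z)-12-hydroxy-15-oate (chiral ligand omitted) | C=C1CC[C@@H]2[C@](C)(CCC[C@]2(C)C(=O)OCC[Si](C)(C)C)[C@H]1C[C@H](O[Cr](Cl)Cl)/C(C)=C\C(=O)OC | intermediate
18 | (12S)-labda-8(17),13-dien-15,12-olide 19-[2-(trimethylsilyl)ethyl] ester | C=C1CC[C@@H]2[C@](C)(CCC[C@]2(C)C(=O)OCC[Si](C)(C)C)[C@H]1C[C@@H]1OC(=O)C=C1C | intermediate
19 | lithium (12S,13Z)-12-hydroxy-19-[2-(trimethylsilyl)ethoxy]-19-oxolabda-8(17),13-dien-15-oate | C=C1CC[C@@H]2[C@](C)(CCC[C@]2(C)C(=O)OCC[Si](C)(C)C)[C@H]1C[C@H](O)/C(C)=C\C(=O)[O-].[Li+] | intermediate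
20 | (12S,13Z)-12-hydroxylabda-8(17),13-diene-15,19-dioic acid | C=C1CC[C@@H]2[C@](C)(CCC[C@]2(C)C(=O)O)[C@H]1C[C@H](O)/C(C)=C\C(=O)O | target

Total step count: 11. Longest linear sequence: 10 (steps 1–8, 10, 11).

Steps most likely to fail

Step 10. Facial selectivity at the unbranched C12 aldehyde may be poor, because everything depends on the ligand sphere. The alkenylmetal may also lose part of its geometry through an allenolate-type form.
The fallback sets out from 13. It replaces the alkenylchromium by a zinc acetylide: methyl propiolate, Me2Zn and the ProPhenol ligand antipode that gives 12S, in toluene, should furnish the γ-hydroxy ynoate F1. Syn carbocupration of F1 with excess Me2CuLi (THF, −78 °C), followed by protonation, places the new C16 methyl on C13 and leaves C12 cis to the ester. The adduct lactonises on work-up and the sequence returns to the route at 18.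

Step 6. The alkoxyl radical may be reduced to the aldehyde stage instead of fragmenting. The C14 radical may also be intercepted by hydrogen abstraction or by capture by the C12 carboxyl before copper oxidises it.
The fallback sets out from 9 and uses two-electron steps plus a classical oxidative decarboxylation.
- Ozonolysis with Me2S work-up gives the seco aldehyde acid F2.
- Carbodiimide coupling with MeNHOMe·HCl gives the aldehyde Weinreb amide F3.
- Pinnick oxidation (NaClO2, NaH2PO4, 2-methylbut-2-ene) gives the C13 acid F4.
- Pb(OAc)4/Cu(OAc)2/pyridine in hot benzene removes C13 as CO2 and installs the 8(17)-methylene, rejoining the route at 12.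

Step 11. The free (Z)-γ-hydroxy acid may relactonise during protonation and purification. Hydroxide may also partly epimerise C12 before ring opening is complete.
The fallback sets out from 18 and moves all purification to a protected stage.
- After the LiOH opening, the crude salt is silylated (Et3SiOTf, 2,6-lutidine, CH2Cl2; aqueous work-up cleaves the silyl ester). This gives the 12-O-triethylsilyl acid F5, which cannot lactonise and can be chromatographed and checked for C12 integrity.
- TASF in DMF then removes both silicon groups under nearly neutral conditions.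
- The salt is converted to the free diacid on a weakly acidic cation-exchange resin at 0–4 °C and freeze-dried, arriving at 20.

Further compounds
F1 | step 10 | methyl (12S)-12-hydroxy-16-norlabd-8(17)-en-13-yn-15-oate 19-[2-(trimethylsilyl)ethyl] ester (γ-hydroxy ynoate) | C=C1CC[C@@H]2[C@](C)(CCC[C@]2(C)C(=O)OCC[Si](C)(C)C)[C@H]1C[C@H](O)C#CC(=O)OC
F2 | step 6 | 12,13-seco-podocarpane C12 acid C13 aldehyde, 19-[2-(trimethylsilyl)ethyl] ester | C1C[C@@H]2[C@](C)(CCC[C@]2(C)C(=O)OCC[Si](C)(C)C)[C@@H](CC(=O)O)[C@@H]1CC=O
F3 | step 6 | 12,13-seco-podocarpane C12 Weinreb amide C13 aldehyde | C1C[C@@H]2[C@](C)(CCC[C@]2(C)C(=O)OCC[Si](C)(C)C)[C@@H](CC(=O)N(C)OC)[C@@H]1CC=O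
F4 | step 6 | 12,13-seco-podocarpane C12 Weinreb amide C13 acid | C1C[C@@H]2[C@](C)(CCC[C@]2(C)C(=O)OCC[Si](C)(C)C)[C@@H](CC(=O)N(C)OC)[C@@H]1CC(=O)O
F5 | step 11 | (12S,13Z)-12-(triethylsilyloxy)labda-8(17),13-diene-15,19-dioic acid 19-[2-(trimethylsilyl)ethyl] ester | C=C1CC[C@@H]2[C@](C)(CCC[C@]2(C)C(=O)OCC[Si](C)(C)C)[C@H]1C[C@H](O[Si](CC)(CC)CC)/C(C)=C\C(=O)O
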